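At early times both substrates meet the same catalyst and the same coupling partner, so I follow one number: E, the natural logarithm of right-handed over left-handed substrate. E starts at zero on a racemate and, read pseudo-first-order, climbs at a pace k, so E = kt. Integrated, the excess is (exp E − 1)/(exp E + 1). The wanted excess therefore asks for E = 2.94, the clearing mark.

in all of them: gas 72 mM (held); free catalyst 0.5 mol%; impurity 0.78 mM
- elm: left-handed substrate 0.76 M; right-handed substrate 0.76 M; run made earlier
- cedar: left-handed substrate 1.2 M; right-handed substrate 1.2 M; run made earlier
- flask: left-handed substrate 0.54 M; right-handed substrate 0.54 M; time 3.0 h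

| run | time / h | right-handed substrate / % | left-handed substrate / % |
|---|---|---|---|
| elm | 0.200 | 50 | 32 |
| elm | 0.417 | 52 | 15 |
| elm | 1.00 | 48 | 3 |
| elm | 2.50 | 46 | 0 |
| cedar | 0.200 | 50 | 35 |
| cedar | 0.417 | 49 | 22 |
| cedar | 1.00 | 51 | 1 |
| cedar | 2.50 | 47 | 1 |

(each reading ± 1.5 percentage points)

1. whether the excess of right-handed substrate over left-handed substrate among what is left of the two reaches 90 % by 3.0 h (yes / no)
2. the highest excess of right-handed substrate over left-handed substrate among what is left of the two up to 3.0 h

- free catalyst is single-handed; left-handed substrate and right-handed substrate are mirror images of each other, charged as a racemate, each of them at the stated concentration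
- at the start none of coupling partner is dissolved
- the numbers in the tables scatter with a standard deviation of 1.5 percentage points
- candidate steps: coupling partner + free catalyst + right-handed substrate -> free catalyst + right-handed product; 2 free catalyst <-> resting dimer; coupling partner + free catalyst + left-handed substrate -> free catalyst + left-handed product; free catalyst + impurity -> spent catalyst; gas <-> coupling partner

The elm reading at 0.417 h gives k = 2.98 h⁻¹. I take the impurity to remove catalyst one for one, which leaves 1.92 mM in the flask and 3.02 mM in elm. I assume that the share of that catalyst kept free of resting dimer and the coupling partner both stand no lower in the flask, whose substrate charge is smaller. So I scale k by the catalyst ratio as a floor: 1.90 h⁻¹. That reaches the mark by 1.55 h, earlier than the limit, and gives at least 99.3 % at 3.0 h. The ceiling is 100 %.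

My bracket runs from 99.3 % to 100 %; the forecast says yes and 99.5 %, and expects that the excess “reaches about 99% or higher”.

The flask gives yes and >99.9 %.

    coupling partner + free catalyst + right-handed substrate → free catalyst + right-handed product (k = 4.24 M⁻² min⁻¹)
    2 free catalyst ⇌ resting dimer, settled at all times (K = 289 M⁻¹)
    coupling partner + free catalyst + left-handed substrate → free catalyst + left-handed product (k = 834 M⁻² min⁻¹)
    free catalyst + impurity → spent catalyst (k = 40100 M⁻¹ min⁻¹)
    gas ⇌ coupling partner, rate k5*(csat - [coupling partner]) (kL = 0.545 min⁻¹)

The flask reaches the wanted excess at 0.963 h, with right-handed substrate at 49.3 % of the two substrates charged together. The clearing mark over that time gives a mean pace of 3.05 h⁻¹, above the floor. The elm reading at 1.00 h, with its scatter, stands at E = 2.77, under the mark.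

The runs are calculated on assumed constants; scatter was added.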